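The closed, stirred vessel starts with electrophile, nucleophile and protic impurity. The questions are where it stops and how much nucleophile stays free.

| setting | blue | violet | green | flask |
|---|---|---|---|---|
| electrophile | 0.070 M | 0.11 M | 0.050 M | 0.050 M |
| nucleophile | 3 equiv | 3 equiv | 3 equiv | 3.00 equiv |
| protic impurity | 0.025 M | 0.025 M | 0.038 M | 0.0250 M |
| remark | run made earlier | run made earlier | run made earlier |  |
| time |  |  |  | 4.0 d |

| run | time / d | electrophile / % | product / % |
|---|---|---|---|
| blue | 0.125 | 59 | 42 |
| blue | 0.333 | 30 | 68 |
| blue | 0.625 | 17 | 80 |
| blue | 1.04 | 9 | 94 |
| blue | 1.67 | 3 | 95 |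
| blue | 2.08 | 1 | 100 |
| blue | 2.50 | 4 | 100 |
| violet | 0.208 | 30 | 71 |
| violet | 0.333 | 16 | 86 |
| violet | 0.417 | 12 | 86 |
| violet | 0.625 | 5 | 95 |
| violet | 1.04 | 3 | 96 |
| violet | 1.67 | 1 | 100 |
| violet | 2.50 | 0 | 99 |
| green | 0.500 | 40 | 64 |
| green | 1.04 | 24 | 79 |
| green | 1.25 | 16 | 85 |
| green | 2.08 | 14 | 92 |
| green | 2.50 | 6 | 92 |

(readings scatter by 2 percentage points)

- the earlier runs were read with a standard deviation of 2 percentage points
- steps thought possible: electrophile + nucleophile -> acid set free + product; nucleophile + acid set free <-> protonated nucleophile; acid set free -> by-product carried off; nucleophile + protic impurity -> quenched reagent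
- the earlier runs do not show how much of nucleophile is bound; that part of a forecast is a guess

- part of the electrophile that has reacted at 4.0 d
- share of the unused nucleophile that is free and not bound as protonated nucleophile, at 4.0 d

1. Each protic impurity is counted as taking one nucleophile. Each electrophile takes one to react, and its acid set free is counted as binding a second.

2. For this flask, the nucleophile left after quenching, divided by two per electrophile, is 1.25; call this the margin. By this count, above one the electrophile is the limiting reagent. Below one, with the acid fully bound, the margin is the fraction that can react.

3. The flask's margin exceeds one, so its electrophile is limiting. With the acid fully bound and the electrophile used, the free share is (two margins minus two) over (two margins minus one), or 33.3%.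

4. The margin gives a reckoned stopping point, not a pace. The blue and violet margins are close, 1.32 and 1.39, yet at 0.625 d violet has less electrophile left, 5% against 17%. The green run has the flask's electrophile charge and a smaller margin, 1.12, and shows 6% left at 2.50 d. The flask has the larger margin and a longer time, 4.0 d, so it should have less electrophile left than that green reading.

5. The forecast gives 98.5% reacted and 40% free, holding that “each reaction uses two nucleophiles”. Its free share is above the 33.3% reckoned here.

The flask gives 98.7% reacted and 35.2% free.

    electrophile + nucleophile → acid set free + product (k = 3.20 × 10⁻⁴ M⁻¹ s⁻¹)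
    nucleophile + acid set free ⇌ protonated nucleophile, settled at all times (K = 55000 M⁻¹)
    acid set free → by-product carried off (k = 3.20 × 10⁻⁵ s⁻¹)
    nucleophile + protic impurity → quenched reagent (k = 0.00570 M⁻¹ s⁻¹)

The flask, with its margin of 1.25, keeps 1.31% of its electrophile at 4.00 d. The neighbouring flask has 0.013 M of electrophile at the same equivalents, and its margin is 0.538, below one. By the count of step 1, the nucleophile is the limiting reagent there, and with the acid fully bound the reckoned ceiling is 53.8% reacted. At 4.00 d this neighbour stands under that ceiling, at 47.1% reacted, with 5.25% of its charged nucleophile still unbound.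

(The numbers in the tables were generated by integration from invented constants.)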